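**Retrosynthetic overview**

1. Haterumaimide J ⇒ aldehyde 23 + succinate imide 26. An Evans syn-aldol sets C12 and C13, and ammonia closes the succinimide ring last.
2. 23 ⇒ decalin 19 (C8 carbinol → ketone → exocyclic methylene) ⇒ cyclopropane 18. One cationic operation breaks C10–C11, closes ring B through C10–C5, closes ring A through C4–C3, and places chloride on C2.
3. 18 ⇒ lactone 16 ⇒ acyclic diazoacetate 15. The tethered carbene carbon C11 adds to C9=C10, which forms the C9–C11 bond and closes a temporary γ-lactone and a temporary cyclopropane.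
4. Enabling feature: in ring B, C9 lies between C8 (the sp2 carbon of the exocyclic methylene, carried as a carbinol) and the quaternary C10, and it bears C11H2–C12(O). The 1,4-relation of the C8 and C12 oxygens allows an ester tether, and the gem-dialkyl C10 is the donor end of the C9–C10–C11 ring.
5. 15 ⇒ enone 11 ⇒ Weinreb amide 6 + vinyl bromide 9. Order of ring formation: lactone and cyclopropane (both temporary), ring B, ring A, succinimide.

Key step: step 10

Remark: labdane numbering (C1–C20) of the target is used for all intermediates. α is the face of H5 and H9, and β is the face of the C10 methyl.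

**Step 1**
Reactants: 1 methyl 4-oxobutanoate; 2 2-(triphenylphosphoranylidene)propanal
Product: 3 methyl (E)-5-methyl-6-oxohex-4-enoate
Conditions: toluene, 80 °C
Reagents that add atoms: none
Why: Wittig olefination of the aldehyde with a stabilised ylide should give the E-enal, in which the methyl group is cis to the chain.

**Step 2**
Reactants: 3 methyl (E)-5-methyl-6-oxohex-4-enoate
Product: 4 methyl (E)-6-hydroxy-5-methylhex-4-enoate
Conditions: NaBH4, CeCl3·7H2O, MeOH, 0 °C
Reagents that add atoms: none
Why: Luche reduction delivers hydride 1,2 to the enal and leaves the methyl ester and the alkene geometry untouched.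

**Step 3**
Reactants: 4 methyl (E)-6-hydroxy-5-methylhex-4-enoate
Product: 5 methyl (E)-6-(tert-butyldiphenylsilyloxy)-5-methylhex-4-enoate
Conditions: TBDPSCl, imidazole, DMF, rt
Reagents that add atoms: tert-butyl(chloro)diphenylsilane, CC(C)(C)[Si](Cl)(c1ccccc1)c1ccccc1
Why: Standard silylation of a primary allylic alcohol gives an acid-robust, non-participating ether for the later C18 oxygen.

**Step 4**
Reactants: 5 methyl (E)-6-(tert-butyldiphenylsilyloxy)-5-methylhex-4-enoate
Product: 6 (E)-6-(tert-butyldiphenylsilyloxy)-N-methoxy-N,5-dimethylhex-4-enamide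
Conditions: MeNHOMe·HCl, AlMe3, CH2Cl2, 0 °C to rt
Reagents that add atoms: N,O-dimethylhydroxylamine hydrochloride, CNOC.Cl
Why: Weinreb amide synthesis by aluminium-amide aminolysis of an unhindered ester tolerates both the silyl ether and the alkene.

**Step 5**
Reactants: 7 pent-1-en-4-yne
Product: 9 (E)-1-bromo-2-methylpenta-1,4-diene, via alkenylalane 8 (not isolated)
Conditions: AlMe3, Cp2ZrCl2 (0.2 equiv), CH2Cl2, rt; then NBS, THF, −30 °C
Reagents that add atoms: trimethylaluminium, C[Al](C)C; N-bromosuccinimide, O=C1CCC(=O)N1Br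
Why: Negishi carboalumination adds Me–Al syn across the terminal alkyne only, placing methyl on the internal carbon, and bromodealumination with retention fixes the E geometry of the future C9=C10.

**Step 6**
Reactants: 9 (E)-1-bromo-2-methylpenta-1,4-diene; 6 (E)-6-(tert-butyldiphenylsilyloxy)-N-methoxy-N,5-dimethylhex-4-enamide
Product: 11 (4E,9E)-11-(tert-butyldiphenylsilyloxy)-4,10-dimethylundeca-1,4,9-trien-6-one, via vinyllithium 10 (not isolated)
Conditions: t-BuLi (2 equiv), Et2O, −78 °C; then 6, THF, −78 °C; then H2O
Reagents that add atoms: none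
Why: Bromine–lithium exchange proceeds with retention, and acylation by the Weinreb amide stops at the ketone because the chelated tetrahedral adduct survives until the quench.

**Step 7**
Reactants: 11 (4E,9E)-11-(tert-butyldiphenylsilyloxy)-4,10-dimethylundeca-1,4,9-trien-6-one
Product: 12 (6R,4E,9E)-11-(tert-butyldiphenylsilyloxy)-4,10-dimethylundeca-1,4,9-trien-6-ol
Conditions: (S)-2-methyl-CBS-oxazaborolidine (0.2 equiv), catecholborane, toluene, −78 °C; then H2O
Reagents that add atoms: none
Why: Corey–Bakshi–Shibata reduction treats the alkenyl group as the large substituent, so the (S)-catalyst should give the (R)-carbinol at C8, and catecholborane at low temperature spares the alkenes.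

**Step 8**
Reactants: 12 (6R,4E,9E)-11-(tert-butyldiphenylsilyloxy)-4,10-dimethylundeca-1,4,9-trien-6-ol; 13 bromoacetyl bromide
Product: 14 bromoacetate of 12
Conditions: pyridine, CH2Cl2, 0 °C
Reagents that add atoms: none
Why: O-acylation at oxygen leaves C8 untouched and attaches the two-carbon unit C11–C12 through the ester tether.

**Step 9**
Reactants: 14 bromoacetate of 12
Product: 15 diazoacetate of 12
Conditions: N,N'-ditosylhydrazine, DBU, THF, 0 °C
Reagents that add atoms: N,N'-ditosylhydrazine, Cc1ccc(cc1)S(=O)(=O)NNS(=O)(=O)c1ccc(C)cc1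
Why: N-alkylation of the ditosylhydrazine by the bromoacetate, followed by base-induced loss of two sulfinates, is an established mild route to diazoacetates that avoids acid and heat.

**Step 10**
Reactants: 15 diazoacetate of 12
Product: 16 cyclopropane-fused lactone (8R)-6-exo-allyl-6-endo-methyl-4-exo-[(E)-5-(tert-butyldiphenylsilyloxy)-4-methylpent-3-enyl]-3-oxabicyclo[3.1.0]hexan-2-one
Conditions: Rh2(cap)4 (1 mol %; cap = caprolactamate), CH2Cl2, reflux, slow addition of 15
Reagents that add atoms: none
Why: Loss of N2 from 15 at Rh2(cap)4 gives an electrophilic rhodium carbene at C11 that adds in a concerted, asynchronous syn fashion to the nearest alkene, bonding first to the less substituted C9 and then to C10. The closest known reaction type is the intramolecular cyclopropanation of allylic diazoacetates with dirhodium carboxamidates. Two temporary rings close: the γ-lactone (O, C8, C9, C11, C12) by 5-exo attack of C11 on C9, and the cyclopropane (C9, C10, C11) by 3-exo collapse of C11 onto C10. C9 and C11 are controlled by the C8 carbinol centre, because A(1,3) strain with the C10 methyl holds H8 in the alkene plane so that the ester oxygen and the carbene reach one face only and the C7 chain ends exo, while C10 follows from the E geometry since the addition is syn (methyl endo, allyl exo). The step needs site selectivity for C9=C10 over the remote C4=C5 and C2=C3 alkenes, which the five-membered tether and the low electrophilicity of the carboxamidate-ligated carbene secure. The product stores the C9–C11 bond together with a strained, acceptor-activated C10–C11 bond whose backside is the one trajectory that puts C11 equatorial and the C10 methyl axial in ring B.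

**Step 11**
Reactants: 16 cyclopropane-fused lactone
Product: 17 (8R)-hydroxy Weinreb amide 3-allyl-2-[(1R,4E)-6-(tert-butyldiphenylsilyloxy)-1-hydroxy-5-methylhex-4-enyl]-N-methoxy-N,3-dimethylcyclopropane-1-carboxamide (amide group; hydroxyalkyl group; ring methyl all on one face)
Conditions: MeNHOMe·HCl, AlMe3, CH2Cl2, 0 °C to rt
Reagents that add atoms: N,O-dimethylhydroxylamine hydrochloride, CNOC.Cl
Why: Aluminium-amide aminolysis cleaves the acyl–oxygen bond of the tether, which frees rotation about C8–C9 without touching any stereocentre.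

**Step 12**
Reactants: 17 (8R)-hydroxy Weinreb amide
Product: 18 8-O-tert-butyldimethylsilyl ether of 17
Conditions: TBSOTf, 2,6-lutidine, CH2Cl2, −78 to 0 °C
Reagents that add atoms: tert-butyldimethylsilyl trifluoromethanesulfonate, CC(C)(C)[Si](C)(C)OS(=O)(=O)C(F)(F)F
Why: Buffered silylation blocks relactonisation and gives a non-participating C8 substituent for the cationic step.

**Step 13**
Reactants: 18 8-O-tert-butyldimethylsilyl ether of 17
Product: 19 2α-chloro-8α-(tert-butyldimethylsilyloxy)-18-(tert-butyldiphenylsilyloxy)-13,14,15,16,17-pentanorlabdan-12-oic acid N-methoxy-N-methylamide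
Conditions: SnCl4 (2.5 equiv), CH2Cl2, −78 to −40 °C; then aq NaHCO3
Reagents that add atoms: tin tetrachloride, Cl[Sn](Cl)(Cl)Cl
Why: Proposed new method: SnCl4 chelated by the N-methoxy amide polarises the C10–C11 bond of the gem-dialkyl (donor)/acyl (acceptor) cyclopropane; C5 of the E-alkene attacks C10 from the backside through a chair (6-exo-tet, ring B), so that inversion puts the C10 methyl axial, C11, C4 and the C8 oxygen equatorial and H5 axial; the C4 cation turns by least motion toward the allyl group and is attacked by C3 (6-endo, ring A), which sends the methyl that was cis to C6 axial and CH2OSi equatorial, also the sterically better arrangement opposite the C10 methyl; chloride from tin caps C2 anti to the new C3–C4 bond, that is equatorially, giving a secondary chloride that no longer ionises, whereas tertiary chlorides, alkenes and O-closed (Cloke–Wilson-type) products can re-enter the cation manifold; the tin enolate is protonated at C11 on work-up; the closest known reaction types are the Lewis-acid opening of acylcyclopropanes with olefin participation, the Lewis-acid-catalysed addition of tertiary alkyl chlorides to terminal alkenes and the chloride-terminated Prins cyclisation.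

**Step 14**
Reactants: 19 decalin silyl ether amide
Product: 20 2α-chloro-8α-hydroxy-18-(tert-butyldiphenylsilyloxy)-13,14,15,16,17-pentanorlabdan-12-oic acid N-methoxy-N-methylamide
Conditions: HF (48 % aq), MeCN, 0 °C
Reagents that add atoms: none
Why: Acidic fluoride removes the secondary tert-butyldimethylsilyl ether much faster than the tert-butyldiphenylsilyl ether.

**Step 15**
Reactants: 20 8α-hydroxy amide
Product: 21 2α-chloro-8-oxo-18-(tert-butyldiphenylsilyloxy)-13,14,15,16,17-pentanorlabdan-12-oic acid N-methoxy-N-methylamide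
Conditions: Dess–Martin periodinane, CH2Cl2, rt
Reagents that add atoms: none
Why: Dess–Martin oxidation removes the control centre C8 under neutral conditions, and C9, now α to the ketone, already holds its thermodynamically preferred equatorial side chain.

**Step 16**
Reactants: 21 8-oxo amide
Product: 22 2α-chloro-18-(tert-butyldiphenylsilyloxy)-13,14,15,16-tetranorlabd-8(17)-en-12-oic acid N-methoxy-N-methylamide
Conditions: Ph3PCH3Br, KOt-Bu, THF, 0 °C to rt
Reagents that add atoms: methyltriphenylphosphonium bromide, C[P+](c1ccccc1)(c1ccccc1)c1ccccc1.[Br-]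
Why: Wittig methylenation of 8-oxolabdane-type ketones is established, the equatorial chloride has no antiperiplanar hydrogen for elimination, and any enolisation returns C9 to the equatorial isomer.

**Step 17**
Reactants: 22 exocyclic methylene amide
Product: 23 2α-chloro-18-(tert-butyldiphenylsilyloxy)-13,14,15,16-tetranorlabd-8(17)-en-12-al
Conditions: DIBAL-H, THF, −78 °C; then aq Rochelle salt
Reagents that add atoms: none
Why: Hydride reduction of a Weinreb amide stops at the chelated hemiaminal, which releases the aldehyde only on work-up.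

**Step 18**
Reactants: 24 (R)-4-benzyloxazolidin-2-one; 25 methyl 4-chloro-4-oxobutanoate
Product: 26 methyl 4-[(R)-4-benzyl-2-oxooxazolidin-3-yl]-4-oxobutanoate
Conditions: Et3N, DMAP (cat.), CH2Cl2, 0 °C to rt
Reagents that add atoms: none
Why: DMAP-catalysed N-acylation of the oxazolidinone with the acid chloride gives the known succinate imide without touching the stereocentre.

**Step 19**
Reactants: 26 methyl 4-[(R)-4-benzyl-2-oxooxazolidin-3-yl]-4-oxobutanoate; 23 aldehyde
Product: 28 (12S,13R)-syn-aldol adduct of 23 and 26, via boron enolate 27 (not isolated)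
Conditions: Bu2BOTf, Et3N, CH2Cl2, −78 to 0 °C; then 23, −78 to 0 °C; then pH 7 buffer, MeOH, H2O2, 0 °C
Reagents that add atoms: none
Why: In the Evans syn-aldol reaction the Z-boron enolate reacts through a Zimmerman–Traxler chair on the face away from the (R)-benzyl group, which should set 12S and 13R regardless of the remote decalin centres.

**Step 20**
Reactants: 28 (12S,13R)-syn-aldol adduct
Product: 30 18-O-(tert-butyldiphenylsilyl)haterumaimide J, via primary amide 29 (not isolated)
Conditions: NH3 (7 M in MeOH), 0 °C to rt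
Reagents that add atoms: ammonia, N
Why: Ammonolysis of the unhindered methyl ester gives a primary amide whose nitrogen attacks the activated N-acyloxazolidinone carbonyl (5-exo-trig), closing the succinimide and expelling the auxiliary under conditions mild enough to keep C13.

**Step 21**
Reactants: 30 18-O-(tert-butyldiphenylsilyl)haterumaimide J
Product: 31 haterumaimide J
Conditions: HF·pyridine, pyridine, THF, rt
Reagents that add atoms: none
Why: Buffered fluoride desilylation frees the C18 alcohol without base, so retro-aldol cleavage, C13 epimerisation and migration of the exocyclic alkene are avoided.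

**Compound list**

1 | methyl 4-oxobutanoate | COC(=O)CCC=O | starting material
2 | 2-(triphenylphosphoranylidene)propanal | CC(C=O)=P(c1ccccc1)(c1ccccc1)c1ccccc1 | starting material
3 | methyl (E)-5-methyl-6-oxohex-4-enoate | COC(=O)CC/C=C(\C)C=O | intermediate
4 | methyl (E)-6-hydroxy-5-methylhex-4-enoate | COC(=O)CC/C=C(\C)CO | intermediate
5 | methyl (E)-6-(tert-butyldiphenylsilyloxy)-5-methylhex-4-enoate | COC(=O)CC/C=C(\C)CO[Si](c1ccccc1)(c1ccccc1)C(C)(C)C | intermediate
6 | (E)-6-(tert-butyldiphenylsilyloxy)-N-methoxy-N,5-dimethylhex-4-enamide | CON(C)C(=O)CC/C=C(\C)CO[Si](c1ccccc1)(c1ccccc1)C(C)(C)C | intermediate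
7 | pent-1-en-4-yne | C=CCC#C | starting material
8 | dimethyl[(E)-2-methylpenta-1,4-dienyl]alane (not isolated) | C=CC/C(C)=C/[Al](C)C | intermediate
9 | (E)-1-bromo-2-methylpenta-1,4-diene | C=CC/C(C)=C/Br | intermediate
10 | (E)-2-methylpenta-1,4-dienyllithium (not isolated) | C=CC/C(C)=C/[Li] | intermediate
11 | (4E,9E)-11-(tert-butyldiphenylsilyloxy)-4,10-dimethylundeca-1,4,9-trien-6-one | C=CC/C(C)=C/C(=O)CC/C=C(\C)CO[Si](c1ccccc1)(c1ccccc1)C(C)(C)C | intermediate
12 | (6R,4E,9E)-11-(tert-butyldiphenylsilyloxy)-4,10-dimethylundeca-1,4,9-trien-6-ol (8R in labdane numbering) | C=CC/C(C)=C/[C@H](O)CC/C=C(\C)CO[Si](c1ccccc1)(c1ccccc1)C(C)(C)C | intermediate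
13 | bromoacetyl bromide | O=C(Br)CBr | starting material
14 | bromoacetate of 12 (8R) | C=CC/C(C)=C/[C@H](OC(=O)CBr)CC/C=C(\C)CO[Si](c1ccccc1)(c1ccccc1)C(C)(C)C | intermediate
15 | diazoacetate of 12 (8R) | C=CC/C(C)=C/[C@H](OC(=O)C=[N+]=[N-])CC/C=C(\C)CO[Si](c1ccccc1)(c1ccccc1)C(C)(C)C | intermediate
16 | cyclopropane-fused γ-lactone, 3-oxabicyclo[3.1.0]hexan-2-one with 6-endo-methyl, 6-exo-allyl and 4-exo-[(E)-5-(tert-butyldiphenylsilyloxy)-4-methylpent-3-enyl] (8R) | O=C1O[C@H](CC/C=C(\C)CO[Si](c3ccccc3)(c3ccccc3)C(C)(C)C)[C@@H]2[C@H]1[C@@]2(C)CC=C | intermediate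
17 | hydroxy Weinreb amide; cyclopropane with C11 amide, C9 (8R)-hydroxyalkyl and C10 methyl on one face, allyl on the other | CON(C)C(=O)[C@H]1[C@@H]([C@H](O)CC/C=C(\C)CO[Si](c2ccccc2)(c2ccccc2)C(C)(C)C)[C@]1(C)CC=C | intermediate
18 | 8-O-tert-butyldimethylsilyl ether of 17 | CON(C)C(=O)[C@H]1[C@@H]([C@H](O[Si](C)(C)C(C)(C)C)CC/C=C(\C)CO[Si](c2ccccc2)(c2ccccc2)C(C)(C)C)[C@]1(C)CC=C | intermediate
19 | trans-decalin: 2α-Cl, 4β-Me, 4α-CH2OTBDPS, 5α-H, 8α-OTBS, 9α-H, 10β-Me, C9β-CH2C(O)N(OMe)Me | CC(C)(C)[Si](C)(C)O[C@@H]1CC[C@H]2[C@](C)(CO[Si](c3ccccc3)(c3ccccc3)C(C)(C)C)C[C@H](Cl)C[C@]2(C)[C@H]1CC(=O)N(C)OC | intermediate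
20 | 8α-alcohol from 19 | O[C@@H]1CC[C@H]2[C@](C)(CO[Si](c3ccccc3)(c3ccccc3)C(C)(C)C)C[C@H](Cl)C[C@]2(C)[C@H]1CC(=O)N(C)OC | intermediate
21 | 8-ketone from 20 | O=C1CC[C@H]2[C@](C)(CO[Si](c3ccccc3)(c3ccccc3)C(C)(C)C)C[C@H](Cl)C[C@]2(C)[C@H]1CC(=O)N(C)OC | intermediate
22 | 8(17)-methylene Weinreb amide | C=C1CC[C@H]2[C@](C)(CO[Si](c3ccccc3)(c3ccccc3)C(C)(C)C)C[C@H](Cl)C[C@]2(C)[C@H]1CC(=O)N(C)OC | intermediate
23 | 2α-chloro-18-(tert-butyldiphenylsilyloxy)-13,14,15,16-tetranorlabd-8(17)-en-12-al | C=C1CC[C@H]2[C@](C)(CO[Si](c3ccccc3)(c3ccccc3)C(C)(C)C)C[C@H](Cl)C[C@]2(C)[C@H]1CC=O | intermediate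
24 | (R)-4-benzyloxazolidin-2-one | O=C1N[C@H](Cc2ccccc2)CO1 | starting material
25 | methyl 4-chloro-4-oxobutanoate | COC(=O)CCC(Cl)=O | starting material
26 | methyl 4-[(R)-4-benzyl-2-oxooxazolidin-3-yl]-4-oxobutanoate | COC(=O)CCC(=O)N1[C@H](Cc2ccccc2)COC1=O | intermediate
27 | Z-dibutylboron enolate of 26 (not isolated) | COC(=O)C/C=C(\OB(CCCC)CCCC)N1[C@H](Cc2ccccc2)COC1=O | intermediate
28 | (12S,13R)-syn-aldol adduct | C=C1CC[C@H]2[C@](C)(CO[Si](c3ccccc3)(c3ccccc3)C(C)(C)C)C[C@H](Cl)C[C@]2(C)[C@H]1C[C@H](O)[C@@H](CC(=O)OC)C(=O)N1[C@H](Cc3ccccc3)COC1=O | intermediate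
29 | C15 primary amide of 28 (not isolated) | C=C1CC[C@H]2[C@](C)(CO[Si](c3ccccc3)(c3ccccc3)C(C)(C)C)C[C@H](Cl)C[C@]2(C)[C@H]1C[C@H](O)[C@@H](CC(N)=O)C(=O)N1[C@H](Cc3ccccc3)COC1=O | intermediate
30 | 18-O-(tert-butyldiphenylsilyl)haterumaimide J | C=C1CC[C@H]2[C@](C)(CO[Si](c3ccccc3)(c3ccccc3)C(C)(C)C)C[C@H](Cl)C[C@]2(C)[C@H]1C[C@H](O)[C@H]1CC(=O)NC1=O | intermediate
31 | haterumaimide J | C=C1CC[C@H]2[C@](C)(CO)C[C@H](Cl)C[C@]2(C)[C@H]1C[C@H](O)[C@H]1CC(=O)NC1=O | target

**Step count**

The route has 21 steps in total. The longest linear sequence is 19 steps (steps 1–4, 6–17 and 19–21).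

**Steps most likely to fail**

1. **Step 13.**
   - Risk: the cation manifold may leak before ring A closes, through hydride shift from C5 to C4, proton loss, or capture of C10 by the amide oxygen. Early ionisation followed by rotation about C9–C10 may also erode the C10 configuration.
   - Fallback: set out from 18 and replace the single cascade by two separately optimised ring closures of known type.
   - First closure: a short exposure to one equivalent of SnCl4 at very low temperature performs only the olefin-assisted opening of the acylcyclopropane. Chloride capture at C4 then gives the monocyclic tertiary chloride F1, which is isolated.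
   - Second closure: catalytic ZnCl2·OEt2 in CH2Cl2 adds the tertiary C–Cl bond of F1 across the terminal alkene. This is the known Lewis-acid-catalysed addition of tertiary alkyl chlorides to monosubstituted alkenes, which runs cleanly because the secondary chloride formed ionises more slowly than F1. The fallback returns to the route at 19.

2. **Step 20.**
   - Risk: ammonia may open the oxazolidinone ring instead of displacing it, and the basic medium may cause retro-aldol cleavage or epimerisation at C13.
   - Fallback: set out from 28 and remove the auxiliary first with LiOH/H2O2 to give the hydroxy acid monoester F2. Couple the acid with NH4Cl (EDC, HOBt, i-Pr2NEt) to the primary amide F3. Close the imide onto the methyl ester with catalytic K2CO3 in MeOH, returning at 30.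

3. **Step 6.**
   - Risk: proton transfer from the doubly allylic CH2 to the vinyllithium, followed by isomerisation to a conjugated diene, may consume the nucleophile.
   - Fallback: set out from 6 and from alane 8 (made from 7) and avoid the lithium reagent altogether. DIBAL-H reduces 6 to the aldehyde F4, alane 8 is added directly to F4 to give the racemic allylic alcohol F5, and Dess–Martin oxidation returns to the route at enone 11.

**Further compounds**
F1 | step 13 | monocyclic tertiary chloride (ring B closed; C4–Cl, both C4 epimers; allyl on C10) | CC(C)(C)[Si](C)(C)O[C@@H]1CC[C@@H](C(C)(Cl)CO[Si](c2ccccc2)(c2ccccc2)C(C)(C)C)[C@](C)(CC=C)[C@H]1CC(=O)N(C)OC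
F2 | step 20 | (12S,13R)-hydroxy acid monomethyl ester | C=C1CC[C@H]2[C@](C)(CO[Si](c3ccccc3)(c3ccccc3)C(C)(C)C)C[C@H](Cl)C[C@]2(C)[C@H]1C[C@H](O)[C@@H](CC(=O)OC)C(=O)O
F3 | step 20 | (12S,13R)-C16 primary amide methyl ester | C=C1CC[C@H]2[C@](C)(CO[Si](c3ccccc3)(c3ccccc3)C(C)(C)C)C[C@H](Cl)C[C@]2(C)[C@H]1C[C@H](O)[C@@H](CC(=O)OC)C(N)=O
F4 | step 6 | (E)-6-(tert-butyldiphenylsilyloxy)-5-methylhex-4-enal | O=CCC/C=C(\C)CO[Si](c1ccccc1)(c1ccccc1)C(C)(C)C
F5 | step 6 | racemic (4E,9E)-11-(tert-butyldiphenylsilyloxy)-4,10-dimethylundeca-1,4,9-trien-6-ol | C=CC/C(C)=C/C(O)CC/C=C(\C)CO[Si](c1ccccc1)(c1ccccc1)C(C)(C)C
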